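**Strategy.** The chromone is cut at C3–C4 and O1–C8a, which leads back to heptadecan-2-one and 2,4,6-trifluorobenzoyl chloride. The feature used is the 1,3,5-oxygenation of the benzo ring around C4a (O1 on C8a, hydroxyls on C5 and C7): each oxygen stands where a C–F bond ortho or para to the C4 carbonyl can be placed. In one flask the methyl-side lithium enolate of the ketone is C-acylated and the diketonate oxygen then displaces an ortho fluoride, closing the pyranone ring. The two remaining fluorides are exchanged for methoxide and the methyl ethers are cleaved.

Key step: step 1

Remark: the target has no stereocentre and no stereogenic double bond; it is achiral, so no enantiocontrol is needed.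

**Step 1**
Reactants: 1 heptadecan-2-one; 2 2,4,6-trifluorobenzoyl chloride
Product: 5 5,7-difluoro-2-pentadecyl-4H-chromen-4-one, via lithium heptadec-1-en-2-olate 3 (not isolated), via 1-(2,4,6-trifluorophenyl)octadecane-1,3-dione 4 (not isolated)
Conditions: 1 (THF solution) added to LiHMDS (2.1 equiv), THF, −78 °C; 2 (1.0 equiv) added slowly, −78 → 0 °C; then DMF, 60 °C
Reagents that add atoms: none
Why: Kinetic deprotonation of 1 by the hindered amide at −78 °C, with base always in excess so that no free ketone can equilibrate the enolate, should give the methyl-side enolate 3, which attacks the acid chloride at carbon (Claisen-type C-acylation, bond C3–C4); the second equivalent of base at once turns diketone 4 into its lithium enolate, and a second acylation is avoided because 2 is the limiting reagent. On warming with DMF, which loosens the lithium chelate so that the oxygen on C2 can turn towards the arene, this oxygen adds to an ortho C–F carbon, the Meisenheimer anion is stabilised by the C4 carbonyl and inductively by the two meta fluorines, and loss of fluoride forms O1–C8a (intramolecular SNAr, the known one-pot chromone and 4-quinolone synthesis from 2-halobenzoyl chlorides and enolates). The pyranone closes as a six-membered ring by O-attack on an aromatic sp2 carbon (6-exo-trig counted on the C8–C8a π bond); the central carbon of the diketonate cannot compete, since it would close a four-membered ring. No stereocentre is formed. C- over O-acylation is secured by the tightly bound lithium counter-ion in THF at low temperature, methyl over methylene enolisation by the kinetic conditions, and the ring closure has no regiochemical choice because both ortho fluorines are equivalent and the para fluorine is out of reach.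

**Step 2**
Reactants: 5 5,7-difluoro-2-pentadecyl-4H-chromen-4-one
Product: 8 5,7-dimethoxy-2-pentadecyl-4H-chromen-4-one, via 7-fluoro-5-methoxy-2-pentadecyl-4H-chromen-4-one 6 (not isolated), via 5-fluoro-7-methoxy-2-pentadecyl-4H-chromen-4-one 7 (not isolated)
Conditions: NaOMe (5 equiv, anhydrous), MeOH/THF, 65 °C; dilute aq. HCl work-up
Reagents that add atoms: sodium methoxide, [Na+].[O-]C
Why: Nucleophilic aromatic substitution by addition–elimination: the fluorides sit ortho (C5) and para (C7) to the C4 carbonyl, which takes up the charge of each Meisenheimer adduct, the first methoxy group slows the second exchange so that excess methoxide at reflux is used, and the mildly acidic work-up recloses any pyranone opened reversibly by methoxide at C2.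

**Step 3**
Reactants: 8 5,7-dimethoxy-2-pentadecyl-4H-chromen-4-one
Product: 10 5,7-dihydroxy-2-pentadecyl-4H-chromen-4-one, via 5-hydroxy-7-methoxy-2-pentadecyl-4H-chromen-4-one 9 (not isolated)
Conditions: BBr3 (6 equiv), CH2Cl2, −78 °C → rt (40 °C to finish); ice-water
Reagents that add atoms: none
Why: Lewis-acid cleavage of aryl methyl ethers: boron coordinates each ether oxygen and bromide removes the methyl group by SN2, the C5 ether next to the carbonyl falling first through a boron chelate and the C7 ether with the excess reagent on warming, while the pyranone and the saturated chain do not react and water hydrolyses the aryl borates to the two phenols.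

**Compound list**
1 | heptadecan-2-one | CCCCCCCCCCCCCCCC(C)=O | starting material
2 | 2,4,6-trifluorobenzoyl chloride | O=C(Cl)c1c(F)cc(F)cc1F | starting material
3 | lithium heptadec-1-en-2-olate (methyl-side enolate of 1) | [Li+].[O-]C(=C)CCCCCCCCCCCCCCC | intermediate
4 | 1-(2,4,6-trifluorophenyl)octadecane-1,3-dione (held in the flask as its lithium enolate) | CCCCCCCCCCCCCCCC(=O)CC(=O)c1c(F)cc(F)cc1F | intermediate
5 | 5,7-difluoro-2-pentadecyl-4H-chromen-4-one | CCCCCCCCCCCCCCCc1cc(=O)c2c(F)cc(F)cc2o1 | intermediate
6 | 7-fluoro-5-methoxy-2-pentadecyl-4H-chromen-4-one | CCCCCCCCCCCCCCCc1cc(=O)c2c(OC)cc(F)cc2o1 | intermediate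
7 | 5-fluoro-7-methoxy-2-pentadecyl-4H-chromen-4-one | CCCCCCCCCCCCCCCc1cc(=O)c2c(F)cc(OC)cc2o1 | intermediate
8 | 5,7-dimethoxy-2-pentadecyl-4H-chromen-4-one | CCCCCCCCCCCCCCCc1cc(=O)c2c(OC)cc(OC)cc2o1 | intermediate
9 | 5-hydroxy-7-methoxy-2-pentadecyl-4H-chromen-4-one (present as its O-boron chelate until work-up) | CCCCCCCCCCCCCCCc1cc(=O)c2c(O)cc(OC)cc2o1 | intermediate
10 | 5,7-dihydroxy-2-pentadecyl-4H-chromen-4-one (achiral) | CCCCCCCCCCCCCCCc1cc(=O)c2c(O)cc(O)cc2o1 | target

**Total step count:** 3. **Longest linear sequence:** 3 steps.

**Steps most likely to fail**

1. Step 1. Acylation may go to oxygen or to the methylene-side enolate, free amide base may consume the acid chloride, and ring closure from the chelated lithium diketonate may be slow. The fallback sets out from 2 and comes back at 5, and builds the diketone through C2–C3 instead of C3–C4. Lithium dimethylcuprate (Et2O, −78 °C) converts 2 into 1-(2,4,6-trifluorophenyl)ethan-1-one F1, which can also be purchased. Its lithium enolate (LiHMDS, 2.1 equiv, THF, −78 °C) can form on one side only and is acylated with hexadecanoyl chloride to give diketone 4, now isolated after an acidic quench. K2CO3 in DMF at 80 °C then closes the ring by the same fluoride displacement and gives 5.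

2. Step 2. The exchange may stall after the first fluoride because the new methoxy group deactivates the ring, and the prolonged heating may open the pyranone by alkoxide attack at C2. The fallback sets out from 5 and comes back at 10, so it also replaces step 3. Benzyl alcohol and NaH in DMF (0 °C → rt) supply a poorly solvated alkoxide that should exchange both fluorides without long heating and give 5,7-bis(benzyloxy)-2-pentadecyl-4H-chromen-4-one F2. Hydrogenolysis (H2, 1 atm, Pd/C, EtOAc/THF, stopped when debenzylation is complete) should then give 10 under neutral conditions.

3. Step 3. Cleavage of the non-chelated C7 methyl ether may remain incomplete, so that the reaction stops at the 5-hydroxy-7-methoxy stage. The fallback sets out from 8 (or from recovered 9) and comes back at 10. Fusion with pyridinium chloride at about 190 °C removes the methyl groups by protonation of the ether oxygen and SN2 attack of chloride, a Brønsted-acid pathway with no boron chelate to hold the reaction back. This fallback makes no new compound (F0).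

**Further compounds**
F1 | step 1 | 1-(2,4,6-trifluorophenyl)ethan-1-one | CC(=O)c1c(F)cc(F)cc1F
F2 | step 2 | 5,7-bis(benzyloxy)-2-pentadecyl-4H-chromen-4-one | CCCCCCCCCCCCCCCc1cc(=O)c2c(OCc3ccccc3)cc(OCc3ccccc3)cc2o1
F0 | step 3 | none | none
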